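**Retrosynthetic overview**
1. The target is reached by late desilylation and allylic oxidation of a bis-silylated butenolide; the butenolide ring is closed last, from an α-hydroxy ketone and Ph3P=C=C=O.
2. The (E)-trisubstituted alkene, and the bond between the enal α-carbon and its β-CH, come from a directed aldol addition of the lithium enolate of terpenoid ester 8 to sugar-derived aldehyde 14, followed by E1cB dehydration.
3. Ester 8 comes from (+)-sclareolide, which supplies rings A and B with both ring-fusion stereocentres: lactone opening to the tetrasubstituted alkene, reduction, iodination and malonate homologation.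
4. Aldehyde 14 comes from 2-deoxy-L-ribose (dithiane, terminal acetonide, PMB ether), whose C3 carbinol becomes the (R)-configured butenolide C5.
5. Ring order: rings A/B are bought intact; dithiane and dioxolane are temporary; the butenolide ring is formed in step 18.

Assumption: 2-deoxy-L-ribose (drawn open-chain) is bought as a bulk sugar; its C4 configuration is irrelevant because that carbon is later oxidised to the ketone.

Abbreviations: Dec = (4aS,8aS)-2,5,5,8a-tetramethyl-3,4,4a,5,6,7,8,8a-octahydronaphthalen-1-yl; PMBO = 4-methoxybenzyloxy; TBSO = tert-butyldimethylsilyloxy; TBDPSO = tert-butyldiphenylsilyloxy.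

**Route**

Step 1
Reactants: 1 (+)-sclareolide
Product: 2 methyl 2-(Dec)acetate
Conditions: conc. H2SO4, MeOH, 25 °C, 48 h; chromatography (AgNO3-doped silica if needed)
Reagents that add atoms: methanol, CO
Why: Acid-mediated lactone opening by E1 elimination with Fischer esterification gives the thermodynamically preferred tetrasubstituted ring-B alkene, and the two ring-fusion stereocentres are not touched.

Step 2
Reactants: 2 methyl 2-(Dec)acetate
Product: 3 2-(Dec)ethan-1-ol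
Conditions: LiAlH4, THF, 0 °C to rt; H2O/aq. NaOH work-up
Reagents that add atoms: none
Why: Hydride reduction of the ester gives the primary alcohol while the isolated tetrasubstituted alkene is inert.

Step 3
Reactants: 3 2-(Dec)ethan-1-ol
Product: 4 2-(Dec)ethyl iodide
Conditions: PPh3, I2, imidazole, CH2Cl2, 0 °C to rt
Reagents that add atoms: iodine, II
Why: Appel-type iodination converts the unhindered primary alcohol to the iodide by SN2 displacement of the oxyphosphonium group.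

Step 4
Reactants: 4 2-(Dec)ethyl iodide; 5 dimethyl malonate
Product: 7 dimethyl 2-[2-(Dec)ethyl]propanedioate, via sodium dimethyl malonate 6 (not isolated)
Conditions: 5 (3 equiv), NaH (2.5 equiv), THF/DMF, 0 °C; then 4, 65 °C
Reagents that add atoms: none
Why: Malonic ester alkylation, in which the soft and weakly basic malonate anion displaces the primary homoallylic iodide by SN2 with little E2, and excess malonate suppresses dialkylation.

Step 5
Reactants: 7 dimethyl 2-[2-(Dec)ethyl]propanedioate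
Product: 8 methyl 4-(Dec)butanoate
Conditions: LiCl, H2O, DMSO, 150 °C
Reagents that add atoms: none
Why: Krapcho dealkoxycarbonylation, in which chloride demethylates one ester, the carboxylate loses CO2 and water protonates the enolate.

Step 6
Reactants: 9 2-deoxy-L-ribose
Product: 10 (2S,3R)-4-(1,3-dithian-2-yl)butane-1,2,3-triol
Conditions: HS(CH2)3SH, conc. HCl, 0 °C to rt
Reagents that add atoms: propane-1,3-dithiol, SCCCS
Why: Acid-catalysed dithioacetalisation traps the open-chain aldehyde and leaves both carbinol stereocentres untouched.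

Step 7
Reactants: 10 (2S,3R)-4-(1,3-dithian-2-yl)butane-1,2,3-triol
Product: 11 (1R)-2-(1,3-dithian-2-yl)-1-[(4S)-2,2-dimethyl-1,3-dioxolan-4-yl]ethan-1-ol
Conditions: Me2C(OMe)2, p-TsOH·H2O (cat.), acetone, 0 °C to rt
Reagents that add atoms: 2,2-dimethoxypropane, COC(C)(C)OC
Why: Transketalisation under thermodynamic control selects the terminal 1,2-diol (monosubstituted dioxolane) over the cis-disubstituted internal dioxolane, leaving the future butenolide carbinol free.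

Step 8
Reactants: 11 (1R)-2-(1,3-dithian-2-yl)-1-[(4S)-2,2-dimethyl-1,3-dioxolan-4-yl]ethan-1-ol
Product: 13 2-{(2R)-2-[(4S)-2,2-dimethyl-1,3-dioxolan-4-yl]-2-(PMBO)ethyl}-1,3-dithiane, via sodium alkoxide 12 (not isolated)
Conditions: NaH, THF/DMF, 0 °C; then PMBCl, n-Bu4NI (cat.), rt
Reagents that add atoms: 4-methoxybenzyl chloride, COc1ccc(CCl)cc1
Why: Williamson etherification of the secondary alkoxide under iodide catalysis; the dithiane C–H is too weakly acidic for NaH.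

Step 9
Reactants: 13 2-{(2R)-2-[(4S)-2,2-dimethyl-1,3-dioxolan-4-yl]-2-(PMBO)ethyl}-1,3-dithiane
Product: 14 (3R)-3-[(4S)-2,2-dimethyl-1,3-dioxolan-4-yl]-3-(PMBO)propanal
Conditions: MeI (excess), CaCO3, MeCN/H2O (9:1), 45 °C
Reagents that add atoms: water, O
Why: Alkylative dithiane hydrolysis (S-methylation, then attack of water) under buffered near-neutral conditions frees the aldehyde without harming the acetonide or PMB ether and without β-elimination.

Step 10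
Reactants: 8 methyl 4-(Dec)butanoate; 14 (3R)-3-[(4S)-2,2-dimethyl-1,3-dioxolan-4-yl]-3-(PMBO)propanal
Product: 16 methyl (5R)-5-[(4S)-2,2-dimethyl-1,3-dioxolan-4-yl]-3-hydroxy-5-(PMBO)-2-[2-(Dec)ethyl]pentanoate (mixture at C2/C3), via lithium ester enolate 15 (not isolated)
Conditions: LiN(i-Pr)2 (1.1 equiv), THF, −78 °C; then 14, −78 °C; AcOH quench
Reagents that add atoms: none
Why: Directed aldol addition, in which the preformed lithium ester enolate adds to the aldehyde faster than it enolises it; the two new stereocentres form unselectively and are erased in step 11, while the sugar-derived (R) centre is untouched.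

Step 11
Reactants: 16 methyl (5R)-5-[(4S)-2,2-dimethyl-1,3-dioxolan-4-yl]-3-hydroxy-5-(PMBO)-2-[2-(Dec)ethyl]pentanoate
Product: 18 methyl (2E,5R)-5-[(4S)-2,2-dimethyl-1,3-dioxolan-4-yl]-5-(PMBO)-2-[2-(Dec)ethyl]pent-2-enoate, via mesylate 17 (not isolated)
Conditions: MsCl, Et3N, CH2Cl2, 0 °C; then DBU, 0 °C to rt
Reagents that add atoms: none
Why: Mesylation followed by E1cB elimination gives the conjugated enoate with the ester trans to the new chain (E) for steric reasons, and the minor Z isomer is removed by chromatography.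

Step 12
Reactants: 18 methyl (2E,5R)-5-[(4S)-2,2-dimethyl-1,3-dioxolan-4-yl]-5-(PMBO)-2-[2-(Dec)ethyl]pent-2-enoate
Product: 19 methyl (2E,5R,6S)-6,7-dihydroxy-5-(PMBO)-2-[2-(Dec)ethyl]hept-2-enoate
Conditions: AcOH/THF/H2O (3:1:1), 45 °C
Reagents that add atoms: none
Why: Mild acid hydrolysis of the terminal isopropylidene acetal, to which the PMB ether, enoate and tetrasubstituted alkene are stable.

Step 13
Reactants: 19 methyl (2E,5R,6S)-6,7-dihydroxy-5-(PMBO)-2-[2-(Dec)ethyl]hept-2-enoate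
Product: 20 methyl (2E,5R,6S)-7-(TBDPSO)-6-hydroxy-5-(PMBO)-2-[2-(Dec)ethyl]hept-2-enoate
Conditions: TBDPSCl (1.1 equiv), imidazole, CH2Cl2, 0 °C
Reagents that add atoms: tert-butyl(chloro)diphenylsilane, CC(C)(C)[Si](Cl)(c1ccccc1)c1ccccc1
Why: Sterically controlled silylation takes the primary hydroxyl of the 1,2-diol far faster than the flanked secondary one.

Step 14
Reactants: 20 methyl (2E,5R,6S)-7-(TBDPSO)-6-hydroxy-5-(PMBO)-2-[2-(Dec)ethyl]hept-2-enoate
Product: 21 (2E,5R,6S)-7-(TBDPSO)-5-(PMBO)-2-[2-(Dec)ethyl]hept-2-ene-1,6-diol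
Conditions: i-Bu2AlH (4 equiv), CH2Cl2, −78 °C to −40 °C; aq. potassium sodium tartrate
Reagents that add atoms: none
Why: Low-temperature 1,2-reduction of the enoate gives the allylic alcohol without conjugate reduction or loss of alkene geometry.

Step 15
Reactants: 21 (2E,5R,6S)-7-(TBDPSO)-5-(PMBO)-2-[2-(Dec)ethyl]hept-2-ene-1,6-diol
Product: 22 (2S,3R,5E)-1-(TBDPSO)-6-[(TBSO)methyl]-3-(PMBO)-8-(Dec)oct-5-en-2-ol
Conditions: TBSCl (1.05 equiv), imidazole, CH2Cl2, −20 °C to 0 °C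
Reagents that add atoms: tert-butyl(chloro)dimethylsilane, CC(C)(C)[Si](C)(C)Cl
Why: Selective silylation of the unhindered primary allylic alcohol over the hindered secondary alcohol.

Step 16
Reactants: 22 (2S,3R,5E)-1-(TBDPSO)-6-[(TBSO)methyl]-3-(PMBO)-8-(Dec)oct-5-en-2-ol
Product: 23 (3R,5E)-1-(TBDPSO)-6-[(TBSO)methyl]-3-(PMBO)-8-(Dec)oct-5-en-2-one
Conditions: Dess–Martin periodinane, NaHCO3, CH2Cl2, 0 °C to rt
Reagents that add atoms: none
Why: Dess–Martin oxidation of the secondary alcohol under buffered, non-epimerising conditions removes the now superfluous sugar C4 stereocentre.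

Step 17
Reactants: 23 (3R,5E)-1-(TBDPSO)-6-[(TBSO)methyl]-3-(PMBO)-8-(Dec)oct-5-en-2-one
Product: 24 (3R,5E)-1-(TBDPSO)-6-[(TBSO)methyl]-3-hydroxy-8-(Dec)oct-5-en-2-one
Conditions: DDQ (1.3 equiv), CH2Cl2/aq. phosphate buffer pH 7 (10:1), 0 °C
Reagents that add atoms: none
Why: Oxidative PMB cleavage (hydride abstraction, hydrolysis of the oxocarbenium ion) leaves silyl ethers, ketone and alkenes intact and does not epimerise the α-hydroxy ketone at neutral pH.

Step 18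
Reactants: 24 (3R,5E)-1-(TBDPSO)-6-[(TBSO)methyl]-3-hydroxy-8-(Dec)oct-5-en-2-one
Product: 26 (5R)-4-[(TBDPSO)methyl]-5-{(2E)-3-[(TBSO)methyl]-5-(Dec)pent-2-en-1-yl}furan-2(5H)-one, via phosphorane ester 25 (not isolated)
Conditions: Ph3P=C=C=O (1.3 equiv), toluene, 80 °C
Reagents that add atoms: (triphenylphosphoranylidene)ketene, O=C=C=P(c1ccccc1)(c1ccccc1)c1ccccc1
Why: Bestmann cascade, in which the hydroxyl adds to the ketenylidene ylide and the resulting ester-stabilised phosphorane closes onto the adjacent ketone by intramolecular Wittig olefination; no base is present, so the (R) centre is retained.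

Step 19
Reactants: 26 (5R)-4-[(TBDPSO)methyl]-5-{(2E)-3-[(TBSO)methyl]-5-(Dec)pent-2-en-1-yl}furan-2(5H)-one
Product: 27 (5R)-4-[(TBDPSO)methyl]-5-[(2E)-3-(hydroxymethyl)-5-(Dec)pent-2-en-1-yl]furan-2(5H)-one
Conditions: PPTS (cat.), MeOH/CH2Cl2, 0 °C to rt
Reagents that add atoms: none
Why: Acid-catalysed methanolysis removes the primary TBS ether much faster than the bulkier TBDPS ether.

Step 20
Reactants: 27 (5R)-4-[(TBDPSO)methyl]-5-[(2E)-3-(hydroxymethyl)-5-(Dec)pent-2-en-1-yl]furan-2(5H)-one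
Product: 28 (2E)-4-{(2R)-3-[(TBDPSO)methyl]-5-oxo-2,5-dihydrofuran-2-yl}-2-[2-(Dec)ethyl]but-2-enal
Conditions: activated MnO2 (excess), CH2Cl2, rt
Reagents that add atoms: none
Why: Neutral allylic oxidation of the only free hydroxyl gives the (E)-enal without touching the base-sensitive butenolide.

Step 21
Reactants: 28 (2E)-4-{(2R)-3-[(TBDPSO)methyl]-5-oxo-2,5-dihydrofuran-2-yl}-2-[2-(Dec)ethyl]but-2-enal
Product: 29 (2E)-4-[(2R)-3-(hydroxymethyl)-5-oxo-2,5-dihydrofuran-2-yl]-2-[2-(Dec)ethyl]but-2-enal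
Conditions: HF·pyridine, pyridine, THF, 0 °C to rt
Reagents that add atoms: none
Why: Fluoride desilylation under mildly acidic conditions avoids base, to which the γ-acidic butenolide and the δ-acyloxy enal are sensitive.

**Compound list**
1 | (+)-sclareolide, (3aR,5aS,9aS,9bR)-3a,6,6,9a-tetramethyldecahydronaphtho[2,1-b]furan-2(1H)-one | CC1(CCC[C@]2([C@H]1CC[C@@]3([C@@H]2CC(=O)O3)C)C)C | starting material
2 | methyl 2-(Dec)acetate | CC1=C(CC(=O)OC)[C@@]2(C)CCCC(C)(C)[C@@H]2CC1 | intermediate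
3 | 2-(Dec)ethan-1-ol | CC1=C(CCO)[C@@]2(C)CCCC(C)(C)[C@@H]2CC1 | intermediate
4 | 2-(Dec)ethyl iodide | CC1=C(CCI)[C@@]2(C)CCCC(C)(C)[C@@H]2CC1 | intermediate
5 | dimethyl malonate | COC(=O)CC(=O)OC | starting material
6 | sodium dimethyl malonate (formed in the flask) | [Na+].COC(=O)[CH-]C(=O)OC | intermediate
7 | dimethyl 2-[2-(Dec)ethyl]propanedioate | CC1=C(CCC(C(=O)OC)C(=O)OC)[C@@]2(C)CCCC(C)(C)[C@@H]2CC1 | intermediate
8 | methyl 4-(Dec)butanoate | CC1=C(CCCC(=O)OC)[C@@]2(C)CCCC(C)(C)[C@@H]2CC1 | intermediate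
9 | 2-deoxy-L-ribose, (3R,4S)-3,4,5-trihydroxypentanal (open-chain form) | O=CC[C@@H](O)[C@@H](O)CO | starting material
10 | (2S,3R)-4-(1,3-dithian-2-yl)butane-1,2,3-triol | C1(SCCCS1)C[C@@H](O)[C@@H](O)CO | intermediate
11 | (1R)-2-(1,3-dithian-2-yl)-1-[(4S)-2,2-dimethyl-1,3-dioxolan-4-yl]ethan-1-ol | C1(SCCCS1)C[C@@H](O)[C@@H]2COC(C)(C)O2 | intermediate
12 | sodium alkoxide of 11 (formed in the flask) | C1(SCCCS1)C[C@@H]([O-])[C@@H]2COC(C)(C)O2.[Na+] | intermediate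
13 | 2-{(2R)-2-[(4S)-2,2-dimethyl-1,3-dioxolan-4-yl]-2-(PMBO)ethyl}-1,3-dithiane | C1(SCCCS1)C[C@@H](OCc2ccc(OC)cc2)[C@@H]2COC(C)(C)O2 | intermediate
14 | (3R)-3-[(4S)-2,2-dimethyl-1,3-dioxolan-4-yl]-3-(PMBO)propanal | O=CC[C@@H](OCc1ccc(OC)cc1)[C@@H]1COC(C)(C)O1 | intermediate
15 | lithium enolate of 8 (formed in the flask) | CC1=C(CCC=C([O-])OC)[C@@]2(C)CCCC(C)(C)[C@@H]2CC1.[Li+] | intermediate
16 | methyl (5R)-5-[(4S)-2,2-dimethyl-1,3-dioxolan-4-yl]-3-hydroxy-5-(PMBO)-2-[2-(Dec)ethyl]pentanoate (mixture at C2/C3) | CC1=C(CCC(C(=O)OC)C(O)C[C@@H](OCc3ccc(OC)cc3)[C@@H]3COC(C)(C)O3)[C@@]2(C)CCCC(C)(C)[C@@H]2CC1 | intermediate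
17 | 3-O-methanesulfonate of 16 (formed in the flask) | CC1=C(CCC(C(=O)OC)C(OS(C)(=O)=O)C[C@@H](OCc3ccc(OC)cc3)[C@@H]3COC(C)(C)O3)[C@@]2(C)CCCC(C)(C)[C@@H]2CC1 | intermediate
18 | methyl (2E,5R)-5-[(4S)-2,2-dimethyl-1,3-dioxolan-4-yl]-5-(PMBO)-2-[2-(Dec)ethyl]pent-2-enoate | CC1=C(CC/C(C(=O)OC)=C\C[C@@H](OCc3ccc(OC)cc3)[C@@H]3COC(C)(C)O3)[C@@]2(C)CCCC(C)(C)[C@@H]2CC1 | intermediate
19 | methyl (2E,5R,6S)-6,7-dihydroxy-5-(PMBO)-2-[2-(Dec)ethyl]hept-2-enoate | CC1=C(CC/C(C(=O)OC)=C\C[C@@H](OCc3ccc(OC)cc3)[C@@H](O)CO)[C@@]2(C)CCCC(C)(C)[C@@H]2CC1 | intermediate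
20 | methyl (2E,5R,6S)-7-(TBDPSO)-6-hydroxy-5-(PMBO)-2-[2-(Dec)ethyl]hept-2-enoate | CC1=C(CC/C(C(=O)OC)=C\C[C@@H](OCc3ccc(OC)cc3)[C@@H](O)CO[Si](c3ccccc3)(c3ccccc3)C(C)(C)C)[C@@]2(C)CCCC(C)(C)[C@@H]2CC1 | intermediate
21 | (2E,5R,6S)-7-(TBDPSO)-5-(PMBO)-2-[2-(Dec)ethyl]hept-2-ene-1,6-diol | CC1=C(CC/C(CO)=C\C[C@@H](OCc3ccc(OC)cc3)[C@@H](O)CO[Si](c3ccccc3)(c3ccccc3)C(C)(C)C)[C@@]2(C)CCCC(C)(C)[C@@H]2CC1 | intermediate
22 | (2S,3R,5E)-1-(TBDPSO)-6-[(TBSO)methyl]-3-(PMBO)-8-(Dec)oct-5-en-2-ol | CC1=C(CC/C(CO[Si](C)(C)C(C)(C)C)=C\C[C@@H](OCc3ccc(OC)cc3)[C@@H](O)CO[Si](c3ccccc3)(c3ccccc3)C(C)(C)C)[C@@]2(C)CCCC(C)(C)[C@@H]2CC1 | intermediate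
23 | (3R,5E)-1-(TBDPSO)-6-[(TBSO)methyl]-3-(PMBO)-8-(Dec)oct-5-en-2-one | CC1=C(CC/C(CO[Si](C)(C)C(C)(C)C)=C\C[C@@H](OCc3ccc(OC)cc3)C(=O)CO[Si](c3ccccc3)(c3ccccc3)C(C)(C)C)[C@@]2(C)CCCC(C)(C)[C@@H]2CC1 | intermediate
24 | (3R,5E)-1-(TBDPSO)-6-[(TBSO)methyl]-3-hydroxy-8-(Dec)oct-5-en-2-one | CC1=C(CC/C(CO[Si](C)(C)C(C)(C)C)=C\C[C@@H](O)C(=O)CO[Si](c3ccccc3)(c3ccccc3)C(C)(C)C)[C@@]2(C)CCCC(C)(C)[C@@H]2CC1 | intermediate
25 | (triphenylphosphoranylidene)acetate ester of 24 at O-3 (formed in the flask) | CC1=C(CC/C(CO[Si](C)(C)C(C)(C)C)=C\C[C@@H](OC(=O)C=P(c3ccccc3)(c3ccccc3)c3ccccc3)C(=O)CO[Si](c3ccccc3)(c3ccccc3)C(C)(C)C)[C@@]2(C)CCCC(C)(C)[C@@H]2CC1 | intermediate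
26 | (5R)-4-[(TBDPSO)methyl]-5-{(2E)-3-[(TBSO)methyl]-5-(Dec)pent-2-en-1-yl}furan-2(5H)-one | CC1=C(CC/C(CO[Si](C)(C)C(C)(C)C)=C\C[C@H]3OC(=O)C=C3CO[Si](c4ccccc4)(c4ccccc4)C(C)(C)C)[C@@]2(C)CCCC(C)(C)[C@@H]2CC1 | intermediate
27 | (5R)-4-[(TBDPSO)methyl]-5-[(2E)-3-(hydroxymethyl)-5-(Dec)pent-2-en-1-yl]furan-2(5H)-one | CC1=C(CC/C(CO)=C\C[C@H]3OC(=O)C=C3CO[Si](c4ccccc4)(c4ccccc4)C(C)(C)C)[C@@]2(C)CCCC(C)(C)[C@@H]2CC1 | intermediate
28 | (2E)-4-{(2R)-3-[(TBDPSO)methyl]-5-oxo-2,5-dihydrofuran-2-yl}-2-[2-(Dec)ethyl]but-2-enal | CC1=C(CC/C(C=O)=C\C[C@H]3OC(=O)C=C3CO[Si](c4ccccc4)(c4ccccc4)C(C)(C)C)[C@@]2(C)CCCC(C)(C)[C@@H]2CC1 | intermediate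
29 | (2E)-4-[(2R)-3-(hydroxymethyl)-5-oxo-2,5-dihydrofuran-2-yl]-2-[2-(Dec)ethyl]but-2-enal (CNP0197865.2) | CC1=C(CC/C(C=O)=C\C[C@H]2OC(=O)C=C2CO)[C@@]2(C)CCCC(C)(C)[C@@H]2CC1 | target

**Totals and risks**
Total step count: 21. Longest linear sequence: 17 steps (steps 1–5, then 10–21, from 1).

Most likely to fail:

Step 1 (alkene regiochemistry on opening the lactone). The fallback sets out from 1 and returns at 3. LiAlH4 in THF reduces 1 to (1R,2R,4aS,8aS)-1-(2-hydroxyethyl)-2,5,5,8a-tetramethyldecahydronaphthalen-2-ol F1. Ac2O/pyridine acetylates only the primary hydroxyl to give 2-[(1R,2R,4aS,8aS)-2-hydroxy-2,5,5,8a-tetramethyldecahydronaphthalen-1-yl]ethyl acetate F2. PPh3/I2 in CH2Cl2 without base dehydrates the tertiary alcohol regioselectively toward the most substituted alkene, giving 2-(Dec)ethyl acetate F3. K2CO3/MeOH then removes the acetate to give 3.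

Step 11 (E/Z ratio and possible deconjugation in the E1cB dehydration). The fallback sets out from 4 and returns at 18, replacing the addition–elimination by a one-step olefination. Alkylation of the sodium salt of trimethyl phosphonoacetate with 4 (NaH, DMF, 60 °C) gives methyl 2-(dimethoxyphosphoryl)-4-(Dec)butanoate F4. Horner–Wadsworth–Emmons reaction of F4 with aldehyde 14 (NaH, THF, 0 °C to rt) gives enoate 18 after separation of alkene isomers.

Step 18 (sluggish Wittig closure or erosion of the α-stereocentre on heating). The fallback sets out from 24 and returns at 26. Esterification of 24 with (diethoxyphosphoryl)acetic acid (EDC·HCl, DMAP, CH2Cl2, 0 °C) gives (3R,5E)-1-(TBDPSO)-6-[(TBSO)methyl]-8-(Dec)-2-oxooct-5-en-3-yl (diethoxyphosphoryl)acetate F5. Intramolecular Horner–Wadsworth–Emmons closure of F5 under mild conditions (LiCl, i-Pr2NEt, MeCN, rt) gives 26.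

**Further compounds**
F1 | step 1 | (1R,2R,4aS,8aS)-1-(2-hydroxyethyl)-2,5,5,8a-tetramethyldecahydronaphthalen-2-ol | CC1(CCC[C@]2([C@H]1CC[C@@](O)([C@@H]2CCO)C)C)C
F2 | step 1 | 2-[(1R,2R,4aS,8aS)-2-hydroxy-2,5,5,8a-tetramethyldecahydronaphthalen-1-yl]ethyl acetate | CC1(CCC[C@]2([C@H]1CC[C@@](O)([C@@H]2CCOC(C)=O)C)C)C
F3 | step 1 | 2-(Dec)ethyl acetate | CC1=C(CCOC(C)=O)[C@@]2(C)CCCC(C)(C)[C@@H]2CC1
F4 | step 11 | methyl 2-(dimethoxyphosphoryl)-4-(Dec)butanoate | CC1=C(CCC(C(=O)OC)P(=O)(OC)OC)[C@@]2(C)CCCC(C)(C)[C@@H]2CC1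
F5 | step 18 | (3R,5E)-1-(TBDPSO)-6-[(TBSO)methyl]-8-(Dec)-2-oxooct-5-en-3-yl (diethoxyphosphoryl)acetate | CC1=C(CC/C(CO[Si](C)(C)C(C)(C)C)=C\C[C@@H](OC(=O)CP(=O)(OCC)OCC)C(=O)CO[Si](c3ccccc3)(c3ccccc3)C(C)(C)C)[C@@]2(C)CCCC(C)(C)[C@@H]2CC1
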